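**Retrosynthetic overview**

- Feature: ring B is the aryl ring C1'–C6' on the CH2 at lactone C4. It has three neighbouring C–O carbons (C3', C4', C5'), and its alkyl-bearing carbon C1' lies para to the middle one. Dimethyl squarate can supply C3'–C6' and all three oxygens in that order.
- Target ⇒ C3' phenol (O-methylation) ⇒ cut C6'–C1' (Stille coupling at the sp3 carbon of a 4-chlorocyclobutenone) and C2'–C3' (ring opening to a dienylketene, then 6π closure). The fragments are 4-chloro-2,3-dimethoxycyclobutenone and the finished lactone carrying a 2-(tributylstannyl)allyl group (C1', C2' and the benzylic CH2).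
- Stannane ⇒ Markovnikov hydrostannation of the 4-propargyl lactone ⇒ trans benzylation at C3 with 3,4-dimethoxybenzyl bromide ⇒ (R)-4-propargylbutyrolactone ⇒ Evans alkylation of N-pent-4-ynoyl-(S)-4-benzyloxazolidinone with tert-butyl bromoacetate, which sets C4.
- Chloride ⇒ monoreduction of dimethyl squarate, then acid-free deoxychlorination.
- Order of rings: ring A is bought, the lactone ring closes in step 4, ring B closes in step 9.

Key step: step 9

Remark: the chlorocyclobutenone is made and used as the racemate, because its only stereocentre ends as the aromatic CH C6'. 3,4-Dimethoxybenzyl bromide is taken as commercial and is used fresh.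

**Step 1**
Reactants: 1 pent-4-ynoic acid; 2 (S)-4-benzyloxazolidin-2-one
Product: 4 (S)-4-benzyl-3-(pent-4-ynoyl)oxazolidin-2-one, via pent-4-ynoic pivalic anhydride 3 (not isolated)
Conditions: PivCl, Et3N, THF, −20 °C; then LiCl, 2, −20 °C to rt
Reagents that add atoms: pivaloyl chloride, CC(C)(C)C(=O)Cl (its acyl group is held only by 3)
Why: Mixed-anhydride N-acylation of an oxazolidinone: with LiCl and Et3N the carbamate nitrogen attacks the unhindered pentynoyl carbonyl of 3 and not the pivaloyl one, and these weak bases leave the alkyne CH alone.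

**Step 2**
Reactants: 4 (S)-4-benzyl-3-(pent-4-ynoyl)oxazolidin-2-one; 5 tert-butyl bromoacetate
Product: 7 tert-butyl (3R)-3-{[(4S)-4-benzyl-2-oxo-1,3-oxazolidin-3-yl]carbonyl}hex-5-ynoate, via sodium (Z)-enolate 6 (not isolated)
Conditions: NaN(SiMe3)2 (1.1 equiv), THF, −78 °C; then 5, −78 to −40 °C
Reagents that add atoms: NaN(SiMe3)2, C[Si](C)(C)[N-][Si](C)(C)C.[Na+] (its sodium is held only by 6)
Why: Evans alkylation: the imide α-CH2 is many pK units more acidic than the alkyne CH, so one equivalent of base gives only the chelated (Z)-enolate 6, one face of which is covered by the benzyl group of the (S)-auxiliary, and the bromoacetate enters from the open face to set the future lactone C4 as (R), the minor diastereomer being removable by chromatography.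

**Step 3**
Reactants: 7 tert-butyl (3R)-3-{[(4S)-4-benzyl-2-oxo-1,3-oxazolidin-3-yl]carbonyl}hex-5-ynoate
Product: 8 tert-butyl (3R)-3-(hydroxymethyl)hex-5-ynoate
Conditions: LiBH4, H2O (1 equiv), Et2O, 0 °C
Reagents that add atoms: none
Why: Reductive removal of the auxiliary (hydride reduction of an N-acyloxazolidinone): LiBH4 attacks the activated exocyclic imide carbonyl and carries it through to the primary alcohol, while the hindered tert-butyl ester and the alkyne do not react at 0 °C and the stereocentre is carried over unchanged.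

**Step 4**
Reactants: 8 tert-butyl (3R)-3-(hydroxymethyl)hex-5-ynoate
Product: 10 (4R)-4-(prop-2-yn-1-yl)dihydrofuran-2(3H)-one, via (3R)-3-(hydroxymethyl)hex-5-ynoic acid 9 (not isolated)
Conditions: TFA, CH2Cl2, 0 °C to rt
Reagents that add atoms: none
Why: Acidolysis of the tert-butyl ester followed by 5-exo-trig lactonisation of γ-hydroxy acid 9 closes the lactone ring, and the stereocentre, now β to the carbonyl, cannot epimerise.

**Step 5**
Reactants: 10 (4R)-4-(prop-2-yn-1-yl)dihydrofuran-2(3H)-one; 11 3,4-dimethoxybenzyl bromide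
Product: 13 (3R,4R)-3-(3,4-dimethoxybenzyl)-4-(prop-2-yn-1-yl)dihydrofuran-2(3H)-one, via lithium enolate 12 (not isolated)
Conditions: LiN(SiMe3)2 (1.05 equiv), THF, −78 °C; then 11, −78 to −30 °C
Reagents that add atoms: LiN(SiMe3)2, C[Si](C)(C)[N-][Si](C)(C)C.[Li+] (its lithium is held only by 12)
Why: Substrate-controlled alkylation of a lactone enolate, the standard entry to trans-dibenzylbutyrolactones: the bromide approaches the flat enolate 12 on the face away from the C4 propargyl group and so sets C3 as (R), trans to C4, while the lactone α-CH is more acidic than the alkyne CH and any lithium acetylide formed is not alkylated in THF at this temperature.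

**Step 6**
Reactants: 13 (3R,4R)-3-(3,4-dimethoxybenzyl)-4-(prop-2-yn-1-yl)dihydrofuran-2(3H)-one; 14 tributyltin hydride
Product: 15 (3R,4R)-3-(3,4-dimethoxybenzyl)-4-[2-(tributylstannyl)prop-2-en-1-yl]dihydrofuran-2(3H)-one
Conditions: Mo(CO)3(CNtBu)3 (5 mol %), hydroquinone (10 mol %), THF, 55 °C
Reagents that add atoms: none
Why: Molybdenum-catalysed Markovnikov hydrostannation of a 1-alkyne: this isonitrile complex adds Sn–H in a syn sense with tin on the internal carbon, hydroquinone suppresses the radical chain that would put tin on the terminal carbon, the neutral medium spares the lactone and C3, and the terminal isomer has to be removed on Et3N-washed silica because it would end as a wrongly substituted ring B.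

**Step 7**
Reactants: 16 dimethyl squarate
Product: 17 (±)-4-hydroxy-2,3-dimethoxycyclobut-2-en-1-one
Conditions: LiAlH(OtBu)3 (1.05 equiv), THF, −78 to −20 °C; then sat. aq. NH4Cl
Reagents that add atoms: none
Why: Chemoselective 1,2-monoreduction of a cyclobutenedione with a bulky hydride: after the first addition the remaining carbonyl is only a vinylogous ester next to an aluminium alkoxide and is not reduced, the new carbinol centre is racemic and of no consequence, and the nearly neutral quench avoids the acid-induced allylic transposition that would expel methanol.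

**Step 8**
Reactants: 17 (±)-4-hydroxy-2,3-dimethoxycyclobut-2-en-1-one
Product: 18 (±)-4-chloro-2,3-dimethoxycyclobut-2-en-1-one
Conditions: Me2C=C(Cl)NMe2 (1.1 equiv), CH2Cl2, 0 °C; used at once
Reagents that add atoms: 1-chloro-N,N,2-trimethylprop-1-en-1-amine, CC(C)=C(Cl)N(C)C
Why: Deoxychlorination of an alcohol with an α-chloroenamine: the alcohol adds to the reagent to give an alkoxyiminium chloride, chloride then displaces the amide at the allylic, α-keto carbon, and since no HCl is liberated the acid-triggered ionisation of the dialkoxycyclobutenone is held back.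

**Step 9**
Reactants: 15 (3R,4R)-3-(3,4-dimethoxybenzyl)-4-[2-(tributylstannyl)prop-2-en-1-yl]dihydrofuran-2(3H)-one; 18 (±)-4-chloro-2,3-dimethoxycyclobut-2-en-1-one
Product: 22 (3R,4R)-3-(3,4-dimethoxybenzyl)-4-(3-hydroxy-4,5-dimethoxybenzyl)dihydrofuran-2(3H)-one, via 4-alkenylcyclobutenone 19 (not isolated), via dienylketene 20 (not isolated), via cyclohexa-2,4-dienone 21 (not isolated)
Conditions: Pd2(dba)3 (2.5 mol %), P(2-furyl)3 (10 mol %), 18 (1.3 equiv), 1,4-dioxane, 50 °C; then 100 °C
Reagents that add atoms: none
Why: Oxidative addition of 18 to zerovalent palladium ionises the C6'–Cl bond to an η3-oxocyclobutenylpalladium chloride, the alkenyl group of 15 passes from tin to palladium (the weak donor P(2-furyl)3 is chosen to speed this transfer from a hindered 1,1-disubstituted stannane), and reductive elimination makes the bond C6'–C1' of 19. On heating to 100 °C the four-membered ring of 19 breaks between C3' and C6' by thermal 4π conrotation to dienylketene 20, a disrotatory 6π electrocyclisation bonds the ketene carbon C3' to the terminal =CH2 (C2') and thereby closes the six-membered carbocycle ring B, and dienone 21 enolises irreversibly to phenol 22. The closest known reaction type is the Stille coupling of 4-chlorocyclobutenones with alkenylstannanes followed by thermal benzannulation, of which 18 is a new and more electron-rich member. Only the ketene in which the alkenyl group has turned inward can cyclise, but the ring opening is reversible, so the outward isomer returns to 19 and the material should drain through 20. No lasting stereocentre is formed, since both epimers of 19 that arise from racemic 18 converge on one arene, and the neutral medium leaves lactone C3 and C4 untouched. The selectivity required is between the two termini of the η3-allyl unit, CH against C(OMe): bond formation at the less hindered CH terminus, which also keeps the vinylogous ester conjugation, is expected, and from there the sequence OH, OMe, OMe, H, CH2R, H around ring B follows from connectivity.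

**Step 10**
Reactants: 22 (3R,4R)-3-(3,4-dimethoxybenzyl)-4-(3-hydroxy-4,5-dimethoxybenzyl)dihydrofuran-2(3H)-one
Product: 23 (3R,4R)-3-(3,4-dimethoxybenzyl)-4-(3,4,5-trimethoxybenzyl)dihydrofuran-2(3H)-one (target)
Conditions: MeI, K2CO3, acetone, 40 °C
Reagents that add atoms: methyl iodide, CI
Why: Williamson O-methylation: K2CO3 deprotonates only the phenol, the phenoxide attacks MeI by SN2, and the trans lactone is the thermodynamically preferred epimer, so mild base cannot harm C3.

**Compound list**

1 | pent-4-ynoic acid | C#CCCC(=O)O | starting material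
2 | (S)-4-benzyloxazolidin-2-one | O=C1N[C@@H](Cc2ccccc2)CO1 | starting material
3 | pent-4-ynoic pivalic anhydride | C#CCCC(=O)OC(=O)C(C)(C)C | intermediate
4 | (S)-4-benzyl-3-(pent-4-ynoyl)oxazolidin-2-one | C#CCCC(=O)N1[C@@H](Cc2ccccc2)COC1=O | intermediate
5 | tert-butyl bromoacetate | CC(C)(C)OC(=O)CBr | starting material
6 | sodium (Z)-enolate of 4 | C#CC/C=C(\[O-])N1[C@@H](Cc2ccccc2)COC1=O.[Na+] | intermediate
7 | tert-butyl (3R)-3-{[(4S)-4-benzyl-2-oxo-1,3-oxazolidin-3-yl]carbonyl}hex-5-ynoate | C#CC[C@H](CC(=O)OC(C)(C)C)C(=O)N1[C@@H](Cc2ccccc2)COC1=O | intermediate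
8 | tert-butyl (3R)-3-(hydroxymethyl)hex-5-ynoate | C#CC[C@@H](CO)CC(=O)OC(C)(C)C | intermediate
9 | (3R)-3-(hydroxymethyl)hex-5-ynoic acid | C#CC[C@@H](CO)CC(=O)O | intermediate
10 | (4R)-4-(prop-2-yn-1-yl)dihydrofuran-2(3H)-one | C#CC[C@H]1COC(=O)C1 | intermediate
11 | 3,4-dimethoxybenzyl bromide | COc1ccc(CBr)cc1OC | starting material
12 | lithium enolate of 10 | C#CC[C@H]1COC([O-])=C1.[Li+] | intermediate
13 | (3R,4R)-3-(3,4-dimethoxybenzyl)-4-(prop-2-yn-1-yl)dihydrofuran-2(3H)-one | C#CC[C@H]1COC(=O)[C@@H]1Cc1ccc(OC)c(OC)c1 | intermediate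
14 | tributyltin hydride | CCCC[SnH](CCCC)CCCC | starting material
15 | (3R,4R)-3-(3,4-dimethoxybenzyl)-4-[2-(tributylstannyl)prop-2-en-1-yl]dihydrofuran-2(3H)-one | CCCC[Sn](CCCC)(CCCC)C(=C)C[C@H]1COC(=O)[C@@H]1Cc1ccc(OC)c(OC)c1 | intermediate
16 | dimethyl squarate | COC1=C(OC)C(=O)C1=O | starting material
17 | (±)-4-hydroxy-2,3-dimethoxycyclobut-2-en-1-one | COC1=C(OC)C(O)C1=O | intermediate
18 | (±)-4-chloro-2,3-dimethoxycyclobut-2-en-1-one | COC1=C(OC)C(Cl)C1=O | intermediate
19 | (3R,4R)-3-(3,4-dimethoxybenzyl)-4-[2-(2,3-dimethoxy-4-oxocyclobut-2-en-1-yl)prop-2-en-1-yl]dihydrofuran-2(3H)-one, both epimers at the cyclobutenone sp3 carbon | COC1=C(OC)C(C1=O)C(=C)C[C@H]2COC(=O)[C@@H]2Cc3ccc(OC)c(OC)c3 | intermediate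
20 | (3R,4R)-3-(3,4-dimethoxybenzyl)-4-[(3E)-4,5-dimethoxy-2-methylidene-6-oxohexa-3,5-dien-1-yl]dihydrofuran-2(3H)-one (ketene and alkenyl group cis) | O=C=C(OC)/C(OC)=C\C(=C)C[C@H]1COC(=O)[C@@H]1Cc1ccc(OC)c(OC)c1 | intermediate
21 | (3R,4R)-3-(3,4-dimethoxybenzyl)-4-[(3,4-dimethoxy-5-oxocyclohexa-1,3-dien-1-yl)methyl]dihydrofuran-2(3H)-one | O=C1CC(C[C@H]2COC(=O)[C@@H]2Cc3ccc(OC)c(OC)c3)=CC(OC)=C1OC | intermediate
22 | (3R,4R)-3-(3,4-dimethoxybenzyl)-4-(3-hydroxy-4,5-dimethoxybenzyl)dihydrofuran-2(3H)-one | COc1cc(C[C@H]2COC(=O)[C@@H]2Cc2ccc(OC)c(OC)c2)cc(O)c1OC | intermediate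
23 | (3R,4R)-3-(3,4-dimethoxybenzyl)-4-(3,4,5-trimethoxybenzyl)dihydrofuran-2(3H)-one | COc1ccc(C[C@H]2C(=O)OC[C@@H]2Cc2cc(OC)c(OC)c(OC)c2)cc1OC | target

Total step count: 10.
Longest linear sequence: 8 (steps 1–6, 9, 10).

**Steps most likely to fail**

**Step 9.**
- Tin-to-palladium transfer from the hindered 1,1-disubstituted stannane may be slow. The electron-rich chloride could then decay, or the allylpalladium species could dimerise.
- Bond formation could also stray to the methoxy-bearing allyl terminus.
- The stannane could be protodestannylated by the phenol as it forms.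

The fallback sets out from 2 and comes back at 23. It gives up the de novo ring and buys ring B as 3-(3,4,5-trimethoxyphenyl)propanoic acid. PivCl and Et3N convert this acid into 3-(3,4,5-trimethoxyphenyl)propanoic pivalic anhydride F1. F1 acylates 2 (LiCl) to (S)-4-benzyl-3-[3-(3,4,5-trimethoxyphenyl)propanoyl]oxazolidin-2-one F2. NaN(SiMe3)2 at −78 °C gives its sodium (Z)-enolate F3, which 5 alkylates to tert-butyl (3R)-3-{[(4S)-4-benzyl-2-oxo-1,3-oxazolidin-3-yl]carbonyl}-4-(3,4,5-trimethoxyphenyl)butanoate F4. LiBH4 reduces F4 to tert-butyl (3R)-3-(hydroxymethyl)-4-(3,4,5-trimethoxyphenyl)butanoate F5. TFA takes F5 through (3R)-3-(hydroxymethyl)-4-(3,4,5-trimethoxyphenyl)butanoic acid F6 to (4R)-4-(3,4,5-trimethoxybenzyl)dihydrofuran-2(3H)-one F7. LiN(SiMe3)2 gives its lithium enolate F8, and 11 alkylates it anti to the C4 substituent to give 23.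

**Step 8.** The activated alcohol or the chloride itself may ionise to the methoxy-stabilised cyclobutenyl cation. Chloride could then attack an O-methyl group (loss of methyl chloride) or be captured at the methoxy-bearing terminus, so the material may not survive isolation.

The fallback sets out from 17 and comes back at 19, and so at 22. Ac2O, pyridine and catalytic DMAP in CH2Cl2 at 0 °C should give 2,3-dimethoxy-4-oxocyclobut-2-en-1-yl acetate F9, an allylic ester that carries no nucleophilic counter-ion and should keep. A Stille coupling of the allylic acetate type with 15 (Pd2(dba)3, LiCl, DMF, 40 °C) would form the same η3-oxocyclobutenylpalladium chloride only inside the catalytic cycle and deliver 19. Heating 19 at 100 °C gives 22.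

**Step 6.** Regiocontrol may be poor, because the alkyne has no propargylic heteroatom to steer the catalyst. Much tin could then go to the terminal carbon, and separating the isomers may be laborious.

The fallback sets out from 13 and comes back at 15. Ionic Markovnikov hydroiodination (NaI, Me3SiCl, H2O, MeCN, rt) places the halogen on the internal carbon and should give (3R,4R)-3-(3,4-dimethoxybenzyl)-4-(2-iodoprop-2-en-1-yl)dihydrofuran-2(3H)-one F10. Palladium-catalysed stannylation with (Bu3Sn)2 (Pd(PPh3)4, toluene, 80 °C) then exchanges iodine for tin at that same carbon and gives 15, so the position of tin is fixed by connectivity.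

**Further compounds**

F1 | step 9 | 3-(3,4,5-trimethoxyphenyl)propanoic pivalic anhydride | COc1cc(CCC(=O)OC(=O)C(C)(C)C)cc(OC)c1OC
F2 | step 9 | (S)-4-benzyl-3-[3-(3,4,5-trimethoxyphenyl)propanoyl]oxazolidin-2-one | COc1cc(CCC(=O)N2[C@@H](Cc3ccccc3)COC2=O)cc(OC)c1OC
F3 | step 9 | sodium (Z)-enolate of F2 | COc1cc(C/C=C(\[O-])N2[C@@H](Cc3ccccc3)COC2=O)cc(OC)c1OC.[Na+]
F4 | step 9 | tert-butyl (3R)-3-{[(4S)-4-benzyl-2-oxo-1,3-oxazolidin-3-yl]carbonyl}-4-(3,4,5-trimethoxyphenyl)butanoate | COc1cc(C[C@H](CC(=O)OC(C)(C)C)C(=O)N2[C@@H](Cc3ccccc3)COC2=O)cc(OC)c1OC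
F5 | step 9 | tert-butyl (3R)-3-(hydroxymethyl)-4-(3,4,5-trimethoxyphenyl)butanoate | COc1cc(C[C@@H](CO)CC(=O)OC(C)(C)C)cc(OC)c1OC
F6 | step 9 | (3R)-3-(hydroxymethyl)-4-(3,4,5-trimethoxyphenyl)butanoic acid | COc1cc(C[C@@H](CO)CC(=O)O)cc(OC)c1OC
F7 | step 9 | (4R)-4-(3,4,5-trimethoxybenzyl)dihydrofuran-2(3H)-one | COc1cc(C[C@H]2COC(=O)C2)cc(OC)c1OC
F8 | step 9 | lithium enolate of F7 | COc1cc(C[C@H]2COC([O-])=C2)cc(OC)c1OC.[Li+]
F9 | step 8 | 2,3-dimethoxy-4-oxocyclobut-2-en-1-yl acetate | COC1=C(OC)C(OC(C)=O)C1=O
F10 | step 6 | (3R,4R)-3-(3,4-dimethoxybenzyl)-4-(2-iodoprop-2-en-1-yl)dihydrofuran-2(3H)-one | C=C(I)C[C@H]1COC(=O)[C@@H]1Cc1ccc(OC)c(OC)c1
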